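The furan ring is read as an oxidised geranyl chain on the arene, and the route rests on cutting its O1–C2 bond. Furan C2 (the arene-bearing carbon) becomes a CH2 that is both benzylic and allylic, C3=C4 the trisubstituted alkene, and C5 a hydroxymethyl group cis to that CH2. In one operation DDQ removes hydride from this CH2, the hydroxyl oxygen closes the five-membered ring, and a second equivalent aromatises it, leaving the ester-bearing stereocentre untouched. The precursor is the (2E,4S)-1-(2,5-dimethoxyphenyl)-3-(hydroxymethyl)-7-methylocta-2,6-dien-4-yl senecioate, reached from an aryl propyne by ynone reduction, directed trans-hydrostannation and hydroxymethylation; the quinone is unveiled last.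

Key step: step 9

Remark: the carbinol centre is read from the SMILES as (S), the quinone oxygens are taken to come from water in the last step, and methoxyallene, 3-methylbut-2-enoic acid and (tributylstannyl)methanol are taken as purchasable.

Step 1
Reactants: 1 2-bromo-1,4-dimethoxybenzene; 2 methoxyallene (1-methoxypropa-1,2-diene)
Product: 4 1,4-dimethoxy-2-(prop-2-yn-1-yl)benzene, via arylmagnesium bromide 3 (not isolated)
Conditions: Mg, THF, reflux; then CuBr (5 mol %), 2, −20 °C → rt; aq. NH4Cl
Reagents that add atoms: none
Why: Copper-catalysed SN2′ substitution of an allenyl ether by an aryl Grignard reagent, in which the aryl group adds to the CH2 terminus and methoxide leaves from the far end, should give the terminal alkyne directly and avoid the aryl allene that propargyl halides tend to give.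

Step 2
Reactants: 5 4-methylpent-3-enoic acid
Product: 7 N-methoxy-N,4-dimethylpent-3-enamide, via acyl imidazolide 6 (not isolated)
Conditions: CDI, CH2Cl2, 0 °C → rt; then MeNHOMe·HCl, rt
Reagents that add atoms: N,O-dimethylhydroxylamine hydrochloride, CNOC.Cl
Why: Weinreb amide formation by carbonyldiimidazole activation and aminolysis runs without strong base, so the β,γ-double bond should not move into conjugation.

Step 3
Reactants: 4 1,4-dimethoxy-2-(prop-2-yn-1-yl)benzene; 7 N-methoxy-N,4-dimethylpent-3-enamide
Product: 9 1-(2,5-dimethoxyphenyl)-7-methyloct-6-en-2-yn-4-one, via lithium acetylide 8 (not isolated)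
Conditions: n-BuLi, THF, −78 °C; then 7, −78 → −20 °C; cold aq. NH4Cl
Reagents that add atoms: none
Why: Weinreb ketone synthesis, in which kinetic deprotonation at −78 °C takes the acetylenic hydrogen and not the benzylic-propargylic CH2, and the chelated tetrahedral adduct survives until the cold, mildly acidic quench, so that neither over-addition nor isomerisation of the skipped ynone is expected.

Step 4
Reactants: 9 1-(2,5-dimethoxyphenyl)-7-methyloct-6-en-2-yn-4-one
Product: 10 (S)-1-(2,5-dimethoxyphenyl)-7-methyloct-6-en-2-yn-4-ol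
Conditions: Ru[(S,S)-TsDPEN](p-cymene) (1 mol %), i-PrOH, rt
Reagents that add atoms: none
Why: Noyori asymmetric transfer hydrogenation of an alkynyl ketone, in which the alkynyl group takes the position that the aryl group of an aryl ketone takes in the concerted Ru–H/N–H transfer, so the (S,S) complex should deliver hydride to the face that gives the (S) carbinol, while the base-free amido complex spares the skipped ynone.

Step 5
Reactants: 10 (S)-1-(2,5-dimethoxyphenyl)-7-methyloct-6-en-2-yn-4-ol
Product: 11 (2Z,4S)-1-(2,5-dimethoxyphenyl)-7-methyl-3-(tributylstannyl)octa-2,6-dien-4-ol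
Conditions: [Cp*RuCl]4 (2 mol %), Bu3SnH, CH2Cl2, rt
Reagents that add atoms: tributyltin hydride, CCCC[SnH](CCCC)CCCC
Why: Hydroxyl-directed ruthenium-catalysed trans-hydrostannation, in which a hydrogen bond from the free OH to the chloride ligand steers tin to the alkyne carbon next to the carbinol and hydrogen arrives anti, should place tin cis to the CH2Ar group and leave the isolated alkene alone.

Step 6
Reactants: 11 (2Z,4S)-1-(2,5-dimethoxyphenyl)-7-methyl-3-(tributylstannyl)octa-2,6-dien-4-ol
Product: 12 (2Z,4S)-1-(2,5-dimethoxyphenyl)-3-iodo-7-methylocta-2,6-dien-4-ol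
Conditions: I2, CH2Cl2, −78 → 0 °C; aq. Na2S2O3
Reagents that add atoms: iodine, [I][I]
Why: Iododestannation is an ipso substitution at the C–Sn bond that retains the alkene geometry and is far faster than any reaction of iodine with the prenyl alkene or the arene at low temperature.

Step 7
Reactants: 12 (2Z,4S)-1-(2,5-dimethoxyphenyl)-3-iodo-7-methylocta-2,6-dien-4-ol; 13 3-methylbut-2-enoic acid (senecioic acid)
Product: 14 (2Z,4S)-1-(2,5-dimethoxyphenyl)-3-iodo-7-methylocta-2,6-dien-4-yl 3-methylbut-2-enoate
Conditions: DCC, DMAP (cat.), CH2Cl2, 0 °C → rt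
Reagents that add atoms: none
Why: Steglich esterification acylates the oxygen without touching the C–O bond of the stereocentre, and the carbodiimide route avoids the vinylketene that an acid chloride and amine base would form and that leads to the deconjugated 3-methylbut-3-enoate.

Step 8
Reactants: 14 (2Z,4S)-1-(2,5-dimethoxyphenyl)-3-iodo-7-methylocta-2,6-dien-4-yl 3-methylbut-2-enoate; 15 (tributylstannyl)methanol
Product: 16 (2E,4S)-1-(2,5-dimethoxyphenyl)-3-(hydroxymethyl)-7-methylocta-2,6-dien-4-yl 3-methylbut-2-enoate
Conditions: Pd(PPh3)4 (5 mol %), 1,4-dioxane, 80 °C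
Reagents that add atoms: none
Why: Stille coupling in its hydroxymethylation form, in which oxidative addition of the alkenyl iodide to zerovalent palladium and reductive elimination both retain geometry and the α-oxygenated carbon transfers from tin in preference to butyl, should put CH2OH in the place of iodine, cis to the CH2Ar group; 16 is used at once so that the acyl group has no time to shift to the primary hydroxyl.

Step 9
Reactants: 16 (2E,4S)-1-(2,5-dimethoxyphenyl)-3-(hydroxymethyl)-7-methylocta-2,6-dien-4-yl 3-methylbut-2-enoate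
Product: 18 (S)-1-[5-(2,5-dimethoxyphenyl)furan-3-yl]-4-methylpent-3-en-1-yl 3-methylbut-2-enoate, via 2-aryl-2,5-dihydrofuran 17 (not isolated)
Conditions: DDQ (2.3 equiv), 2,6-dichloropyridine, 4 Å MS, ClCH2CH2Cl, 0 °C → rt
Reagents that add atoms: none
Why: DDQ takes hydride (stepwise: electron, proton, electron) from C1 of 16, the only CH2 that is both benzylic to the dimethoxyarene and allylic, and the resulting cation, spread over the arene, C1 and C3, is captured at C1 by the hydroxymethyl oxygen held cis to C1 on the C2=C3 bond, which forms the O1–C2 bond of the future furan. The closest known reaction types are the DDQ-mediated oxidative cyclisation of benzylic or allylic C–H bonds onto tethered alcohols and the DDQ dehydrogenation of 2,5-dihydrofurans, here run consecutively in one flask. The five-membered ring closes by attack of oxygen on the benzylic terminus of the cation, 5-exo-trig with respect to the C1=C(aryl) bond of its quinone-methide-like resonance form, while attack at C3 would require an oxirane. The aryl-bearing carbon of dihydrofuran 17 carries a hydrogen that is benzylic, allylic and alpha to oxygen, so the second equivalent of DDQ removes it readily and loss of a proton from the ring CH2 gives furan 18; the transient stereocentre at that carbon is erased and needs no control, and the (S) carbinol centre lies outside the reacting system. The step needs site selectivity for C1–H over the prenyl C–H bonds, the carbinol C–H and the primary allylic alcohol, and this is secured by the electron-rich 2,5-dimethoxyphenyl ring, by the acyloxy group that deactivates the carbinol C–H, and by the E geometry, which keeps the ester oxygen and the prenyl alkene away from C1. 2,6-Dichloropyridine and 4 Å molecular sieves keep acid and water from diverting the cation or opening the product.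

Step 10
Reactants: 18 (S)-1-[5-(2,5-dimethoxyphenyl)furan-3-yl]-4-methylpent-3-en-1-yl 3-methylbut-2-enoate
Product: 19 (S)-1-[5-(3,6-dioxocyclohexa-1,4-dien-1-yl)furan-3-yl]-4-methylpent-3-en-1-yl 3-methylbut-2-enoate
Conditions: (NH4)2Ce(NO3)6 (2.5 equiv), MeCN/H2O (4:1), 0 °C, 15 min
Reagents that add atoms: water, O
Why: Oxidative demethylation of a 1,4-dimethoxyarene by (NH4)2Ce(NO3)6, in which two one-electron oxidations are each followed by attack of water at a methoxy-bearing ring carbon and loss of methanol, should give the benzoquinone in minutes at 0 °C without involving the stereocentre, the ester or the prenyl alkene.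

Compound list
1 | 2-bromo-1,4-dimethoxybenzene | COc1ccc(OC)c(Br)c1 | starting material
2 | methoxyallene (1-methoxypropa-1,2-diene) | COC=C=C | starting material
3 | (2,5-dimethoxyphenyl)magnesium bromide | COc1ccc(OC)c([Mg]Br)c1 | intermediate
4 | 1,4-dimethoxy-2-(prop-2-yn-1-yl)benzene | C#CCc1cc(OC)ccc1OC | intermediate
5 | 4-methylpent-3-enoic acid | CC(C)=CCC(=O)O | starting material
6 | 1-(1H-imidazol-1-yl)-4-methylpent-3-en-1-one (acyl imidazolide) | CC(C)=CCC(=O)n1ccnc1 | intermediate
7 | N-methoxy-N,4-dimethylpent-3-enamide | CC(C)=CCC(=O)N(C)OC | intermediate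
8 | lithium 3-(2,5-dimethoxyphenyl)prop-1-yn-1-ide | [Li]C#CCc1cc(OC)ccc1OC | intermediate
9 | 1-(2,5-dimethoxyphenyl)-7-methyloct-6-en-2-yn-4-one | CC(C)=CCC(=O)C#CCc1cc(OC)ccc1OC | intermediate
10 | (S)-1-(2,5-dimethoxyphenyl)-7-methyloct-6-en-2-yn-4-ol | CC(C)=CC[C@H](O)C#CCc1cc(OC)ccc1OC | intermediate
11 | (2Z,4S)-1-(2,5-dimethoxyphenyl)-7-methyl-3-(tributylstannyl)octa-2,6-dien-4-ol | CC(C)=CC[C@H](O)C(/[Sn](CCCC)(CCCC)CCCC)=C/Cc1cc(OC)ccc1OC | intermediate
12 | (2Z,4S)-1-(2,5-dimethoxyphenyl)-3-iodo-7-methylocta-2,6-dien-4-ol | CC(C)=CC[C@H](O)C(/I)=C/Cc1cc(OC)ccc1OC | intermediate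
13 | 3-methylbut-2-enoic acid (senecioic acid) | CC(C)=CC(=O)O | starting material
14 | (2Z,4S)-1-(2,5-dimethoxyphenyl)-3-iodo-7-methylocta-2,6-dien-4-yl 3-methylbut-2-enoate | CC(C)=CC[C@H](OC(=O)C=C(C)C)C(/I)=C/Cc1cc(OC)ccc1OC | intermediate
15 | (tributylstannyl)methanol | CCCC[Sn](CO)(CCCC)CCCC | starting material
16 | (2E,4S)-1-(2,5-dimethoxyphenyl)-3-(hydroxymethyl)-7-methylocta-2,6-dien-4-yl 3-methylbut-2-enoate | CC(C)=CC[C@H](OC(=O)C=C(C)C)C(/CO)=C/Cc1cc(OC)ccc1OC | intermediate
17 | (1S)-1-[5-(2,5-dimethoxyphenyl)-2,5-dihydrofuran-3-yl]-4-methylpent-3-en-1-yl 3-methylbut-2-enoate (both epimers at the aryl-bearing ring carbon) | CC(C)=CC[C@H](OC(=O)C=C(C)C)C1=CC(c2cc(OC)ccc2OC)OC1 | intermediate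
18 | (S)-1-[5-(2,5-dimethoxyphenyl)furan-3-yl]-4-methylpent-3-en-1-yl 3-methylbut-2-enoate | CC(C)=CC[C@H](OC(=O)C=C(C)C)c1coc(-c2cc(OC)ccc2OC)c1 | intermediate
19 | (S)-1-[5-(3,6-dioxocyclohexa-1,4-dien-1-yl)furan-3-yl]-4-methylpent-3-en-1-yl 3-methylbut-2-enoate | CC(C)=CC[C@H](OC(=O)C=C(C)C)c1coc(C2=CC(=O)C=CC2=O)c1 | target

Total step count: 10. Longest linear sequence: 9 steps (steps 1, 3, 4, 5, 6, 7, 8, 9, 10); step 2 is a one-step side branch.

Steps most likely to fail

Step 9. What may go wrong is a loss of site selectivity in the hydride abstraction: oxidation of the primary allylic alcohol to the enal, diversion of the cation before the oxygen closes, or over-oxidation of the electron-rich aryl furan by the second equivalent of DDQ. The fallback gives up C–H oxidation and makes the aryl–furan bond by cross-coupling; it sets out from 1 and comes back at 18. Suzuki–Miyaura coupling of 1 with purchased 4-formylfuran-2-boronic acid (Pd(dppf)Cl2, K2CO3, dioxane/H2O, 80 °C) should give 5-(2,5-dimethoxyphenyl)furan-3-carbaldehyde F1. Brown allylation with (−)-Ipc2B(allyl), the antipode that adds to the Si face of aryl aldehydes (Et2O, −78 °C, then NaOH/H2O2), should give (S)-1-[5-(2,5-dimethoxyphenyl)furan-3-yl]but-3-en-1-ol F2. Cross metathesis with excess 2-methylbut-2-ene (second-generation Grubbs catalyst, RuCl2(PCy3)(H2IMes)(=CHPh), CH2Cl2, 40 °C) converts the allyl into the prenyl group and should give (S)-1-[5-(2,5-dimethoxyphenyl)furan-3-yl]-4-methylpent-3-en-1-ol F3. Steglich esterification with 13 (DCC, DMAP) then gives 18.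

Step 8. What may go wrong is slow transfer of the hydroxymethyl group from tin, so that on prolonged heating zerovalent palladium ionises the allylic ester or the acyl group shifts to the new primary hydroxyl. The fallback introduces the carbon before the ester and without palladium; it sets out from 12 and comes back at 16. Deprotonation of 12 with MeLi (1 equiv) and iodine–lithium exchange with t-BuLi (2 equiv) in THF/Et2O at −78 °C, followed by monomeric formaldehyde, should give (2E,4S)-1-(2,5-dimethoxyphenyl)-3-(hydroxymethyl)-7-methylocta-2,6-dien-4-ol F4 with retention of geometry. Selective silylation of the primary hydroxyl (TBSCl, imidazole, CH2Cl2, 0 °C) should give (2E,4S)-3-[(tert-butyldimethylsilyloxy)methyl]-1-(2,5-dimethoxyphenyl)-7-methylocta-2,6-dien-4-ol F5. Esterification with 13 (DCC, DMAP) should give (2E,4S)-3-[(tert-butyldimethylsilyloxy)methyl]-1-(2,5-dimethoxyphenyl)-7-methylocta-2,6-dien-4-yl 3-methylbut-2-enoate F6. Desilylation under weakly acidic conditions (HF·pyridine, THF, 0 °C), chosen to suppress acyl migration, gives 16.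

Step 4. What may go wrong is isomerisation of the doubly skipped ynone to allenyl or dienyl ketones before or during the reduction, together with incomplete facial selectivity. The fallback reduces a silyl ynone that has no benzylic-propargylic hydrogens and attaches the arene afterwards; it sets out from 7 and comes back at 10. Lithium (trimethylsilyl)acetylide and 7 (THF, −78 °C) should give 6-methyl-1-(trimethylsilyl)hept-5-en-1-yn-3-one F7. Transfer hydrogenation with Ru[(S,S)-TsDPEN](p-cymene) in i-PrOH should give (S)-6-methyl-1-(trimethylsilyl)hept-5-en-1-yn-3-ol F8. Desilylation (K2CO3, MeOH, rt) should give (S)-6-methylhept-5-en-1-yn-3-ol F9. Double deprotonation with EtMgBr (2 equiv, THF) and CuBr-catalysed coupling of the alkynylmagnesium bromide with purchased 2,5-dimethoxybenzyl bromide then gives 10.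

Further compounds
F1 | step 9 | 5-(2,5-dimethoxyphenyl)furan-3-carbaldehyde | O=Cc1coc(-c2cc(OC)ccc2OC)c1
F2 | step 9 | (S)-1-[5-(2,5-dimethoxyphenyl)furan-3-yl]but-3-en-1-ol | C=CC[C@H](O)c1coc(-c2cc(OC)ccc2OC)c1
F3 | step 9 | (S)-1-[5-(2,5-dimethoxyphenyl)furan-3-yl]-4-methylpent-3-en-1-ol | CC(C)=CC[C@H](O)c1coc(-c2cc(OC)ccc2OC)c1
F4 | step 8 | (2E,4S)-1-(2,5-dimethoxyphenyl)-3-(hydroxymethyl)-7-methylocta-2,6-dien-4-ol | CC(C)=CC[C@H](O)C(/CO)=C/Cc1cc(OC)ccc1OC
F5 | step 8 | (2E,4S)-3-[(tert-butyldimethylsilyloxy)methyl]-1-(2,5-dimethoxyphenyl)-7-methylocta-2,6-dien-4-ol | CC(C)=CC[C@H](O)C(/CO[Si](C)(C)C(C)(C)C)=C/Cc1cc(OC)ccc1OC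
F6 | step 8 | (2E,4S)-3-[(tert-butyldimethylsilyloxy)methyl]-1-(2,5-dimethoxyphenyl)-7-methylocta-2,6-dien-4-yl 3-methylbut-2-enoate | CC(C)=CC[C@H](OC(=O)C=C(C)C)C(/CO[Si](C)(C)C(C)(C)C)=C/Cc1cc(OC)ccc1OC
F7 | step 4 | 6-methyl-1-(trimethylsilyl)hept-5-en-1-yn-3-one | CC(C)=CCC(=O)C#C[Si](C)(C)C
F8 | step 4 | (S)-6-methyl-1-(trimethylsilyl)hept-5-en-1-yn-3-ol | CC(C)=CC[C@H](O)C#C[Si](C)(C)C
F9 | step 4 | (S)-6-methylhept-5-en-1-yn-3-ol | CC(C)=CC[C@H](O)C#C
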